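**Assumption:** the target is taken exactly as the SMILES gives it: butenolide carbon C16 is R, the side-chain alkene is Z (CH2OH cis to the CH2 that carries the butenolide), and the decalin is 5S,10S as in (+)-sclareolide.

Abbreviations: Dec = (4aS,8aS)-2,5,5,8a-tetramethyl-3,4,4a,5,6,7,8,8a-octahydronaphthalen-1-yl; TBS = tert-butyldimethylsilyl; pin = pinacolato; cod = 1,5-cyclooctadiene; dtbpy = 4,4'-di-tert-butyl-2,2'-bipyridine.

## Retrosynthetic overview

1. The butenolide is unveiled last from a 2,3-disubstituted furan: C–H borylation at C5, then oxidative dearomatisation with enantioselective proton transfer, which sets C16.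
2. The C12–C13 and C14–C15 bonds and the Z alkene come from one three-component union: homodrimenyl Grignard + propargyl alcohol (anti-carbomagnesiation) + methyl 2-(bromomethyl)furan-3-carboxylate.
3. The homodrimenyl bromide comes from (+)-sclareolide (acid elimination, reduction, Appel); the furan electrophile comes from methyl 2-methylfuran-3-carboxylate.
4. Ring order: the decalin is bought in with sclareolide; the five-membered oxygen ring is bought in as a furan and turned into the butenolide in the penultimate step; no other ring is formed.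

## Route

Step 1
Reactants: 1 (+)-sclareolide
Product: 2 methyl 2-Dec-acetate
Conditions: conc. H2SO4, MeOH, 50 °C, 24 h; AgNO3–SiO2 chromatography
Reagents that add atoms: methanol (CO)
Why: Acid opens the tertiary lactone C–O bond (E1), loss of the C9 proton gives the thermodynamically preferred tetrasubstituted alkene and the acid is trapped by Fischer esterification; the ring-fusion centres are untouched and minor alkene isomers are removed on silver nitrate silica.

Step 2
Reactants: 2 methyl 2-Dec-acetate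
Product: 3 2-Dec-ethan-1-ol
Conditions: LiAlH4, THF, 0 °C to rt; Fieser work-up
Reagents that add atoms: none
Why: Standard hydride reduction of an ester to the primary alcohol; the isolated tetrasubstituted alkene is inert.

Step 3
Reactants: 3 2-Dec-ethan-1-ol
Product: 4 2-Dec-ethyl bromide
Conditions: CBr4, PPh3, CH2Cl2, 0 °C
Reagents that add atoms: carbon tetrabromide (BrC(Br)(Br)Br)
Why: Appel reaction converts the unhindered primary alcohol to the bromide under neutral conditions that do not touch the alkene.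

Step 4
Reactants: 5 methyl 2-methylfuran-3-carboxylate
Product: 6 methyl 2-(bromomethyl)furan-3-carboxylate
Conditions: N-bromosuccinimide (1.05 equiv), AIBN (5 mol %), PhCF3, 85 °C
Reagents that add atoms: N-bromosuccinimide (O=C1CCC(=O)N1Br)
Why: Wohl–Ziegler radical bromination at the furfuryl methyl group; the ester deactivates the ring towards electrophilic bromination and makes the bromide stable enough to handle.

Step 5
Reactants: 4 2-Dec-ethyl bromide (1.2 equiv); 7 prop-2-yn-1-ol (1.0 equiv); 6 methyl 2-(bromomethyl)furan-3-carboxylate (1.5 equiv)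
Product: 11 methyl 2-[(2Z)-4-hydroxy-3-(2-Dec-ethyl)but-2-en-1-yl]furan-3-carboxylate, via homodrimenyl Grignard reagent 8 (not isolated), via chloromagnesium propargyl alkoxide 9 (not isolated), via (Z)-alkenylmagnesium alkoxide 10 (not isolated)
Conditions: Mg, THF, 40 °C (4 to 8); i-PrMgCl (1.0 equiv), THF, −20 °C (7 to 9); 8 + 9, CuI (10 mol %), THF/Et2O, −10 °C to rt, 3 h; then 6, −30 to 0 °C; aq NH4Cl
Reagents that add atoms: none
Why: Duboudin–Jousseaume copper-catalysed anti-carbomagnesiation puts the alkyl group on C2 of the propargyl alkoxide and magnesium on C3 inside a five-membered alkoxide chelate (Mg cis to CH2O), and copper-mediated SN2 coupling of this alkenylmagnesium with the furfuryl bromide goes with retention, fixing the Z alkene; the sacrificial i-PrMgCl spares one equivalent of 8.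

Step 6
Reactants: 11 methyl 2-[(2Z)-4-hydroxy-3-(2-Dec-ethyl)but-2-en-1-yl]furan-3-carboxylate
Product: 12 (2Z)-4-[3-(hydroxymethyl)furan-2-yl]-2-(2-Dec-ethyl)but-2-en-1-ol
Conditions: LiAlH4 (1.5 equiv), THF, 0 °C; Fieser work-up
Reagents that add atoms: none
Why: Hydride reduction of the furoate ester to the 3-furylmethanol; the furan and the isolated alkenes are not reduced.

Step 7
Reactants: 12 (2Z)-4-[3-(hydroxymethyl)furan-2-yl]-2-(2-Dec-ethyl)but-2-en-1-ol
Product: 13 bis-TBS ether of 12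
Conditions: TBSCl (2.4 equiv), imidazole (5 equiv), DMF, rt
Reagents that add atoms: tert-butyldimethylsilyl chloride (CC(C)(C)[Si](C)(C)Cl)
Why: Corey silylation of both primary alcohols; the furylmethyl oxygen must be capped so that it cannot attack the enol lactone (acyl transfer) formed in step 9.

Step 8
Reactants: 13 bis-TBS ether of 12
Product: 14 furan-5-yl boronate, 2-{4-(TBSO-methyl)-5-[(2Z)-4-(TBSO)-3-(2-Dec-ethyl)but-2-en-1-yl]furan-2-yl}-4,4,5,5-tetramethyl-1,3,2-dioxaborolane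
Conditions: [Ir(OMe)(cod)]2 (1.5 mol %), dtbpy (3 mol %), B2pin2 (1.0 equiv), THF, 25 °C; short silica plug
Reagents that add atoms: bis(pinacolato)diboron (CC1(C)OB(OC1(C)C)B1OC(C)(C)C(C)(C)O1)
Why: Iridium-catalysed C–H borylation (Ishiyama–Miyaura–Hartwig) is selective for the only free α-position of the furan, and being neutral it avoids deprotonation of the doubly activated furfuryl/allylic CH2; silyl ethers and the hindered alkenes are inert.

Step 9 (key step)
Reactants: 14 furan-5-yl boronate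
Product: 17 (5R)-4-(TBSO-methyl)-5-[(2Z)-4-(TBSO)-3-(2-Dec-ethyl)but-2-en-1-yl]furan-2(5H)-one, via 2-boryloxyfuran 15 (not isolated), via furan-2(3H)-one enol lactone 16 (not isolated)
Conditions: Me3NO (anhydrous, 1.1 equiv), CH2Cl2, 25 °C; N2 purge to remove NMe3; then 9-O-(phenanthren-9-yl)cupreine or 9-O-(phenanthren-9-yl)cupreidine (10 mol %, the pseudoenantiomer that gives (5R)-17), t-BuOH (2 equiv), CH2Cl2, −20 °C, 48 h
Reagents that add atoms: trimethylamine N-oxide (C[N+](C)(C)[O-])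
Why: Proposed new method: N-oxide oxidation of the furyl boronate (boron-to-oxygen 1,2-shift, a known arylboronate hydroxylation) gives the still aromatic 2-boryloxyfuran, tert-butanol releases the 2-hydroxyfuran, which ketonises kinetically at C3 to the enol lactone, and the bifunctional 6'-hydroxy cinchona base then relays the proton from C3 to C5 within a chiral ammonium dienolate ion pair (closest known reaction: cinchona-catalysed enantioselective isomerisation of β,γ- to α,β-unsaturated butenolides), so the ring loses its aromaticity and C16 is set as R in the same flask; the sense of induction must be confirmed on a model, and the minor 16-epimer is removed by HPLC after step 10.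

Step 10
Reactants: 17 (5R)-bis-TBS butenolide
Product: 18 16-epi-luffarin L, (5R)-4-(hydroxymethyl)-5-[(2Z)-4-hydroxy-3-(2-Dec-ethyl)but-2-en-1-yl]furan-2(5H)-one
Conditions: HF·pyridine, THF/pyridine, 0 °C to rt
Reagents that add atoms: none
Why: Buffered fluoride desilylation of two primary TBS ethers under mildly acidic conditions leaves the base-sensitive γ-stereocentre, the lactone and both alkenes untouched.

## Compound list

1 | (+)-sclareolide, (3aR,5aS,9aS,9bR)-3a,6,6,9a-tetramethyldecahydronaphtho[2,1-b]furan-2(1H)-one | C[C@]12CCCC([C@@H]1CC[C@@]3([C@@H]2CC(=O)O3)C)(C)C | starting material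
2 | methyl 2-[(4aS,8aS)-2,5,5,8a-tetramethyl-3,4,4a,5,6,7,8,8a-octahydronaphthalen-1-yl]acetate | CC1=C(CC(=O)OC)[C@@]2(C)CCCC(C)(C)[C@@H]2CC1 | intermediate
3 | 2-[(4aS,8aS)-2,5,5,8a-tetramethyl-3,4,4a,5,6,7,8,8a-octahydronaphthalen-1-yl]ethan-1-ol | CC1=C(CCO)[C@@]2(C)CCCC(C)(C)[C@@H]2CC1 | intermediate
4 | (4aS,8aS)-1-(2-bromoethyl)-2,5,5,8a-tetramethyl-3,4,4a,5,6,7,8,8a-octahydronaphthalene | CC1=C(CCBr)[C@@]2(C)CCCC(C)(C)[C@@H]2CC1 | intermediate
5 | methyl 2-methylfuran-3-carboxylate | COC(=O)c1ccoc1C | starting material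
6 | methyl 2-(bromomethyl)furan-3-carboxylate | COC(=O)c1ccoc1CBr | intermediate
7 | prop-2-yn-1-ol | C#CCO | starting material
8 | (2-Dec-ethyl)magnesium bromide | CC1=C(CC[Mg]Br)[C@@]2(C)CCCC(C)(C)[C@@H]2CC1 | intermediate
9 | chloromagnesium prop-2-yn-1-olate | C#CCO[Mg]Cl | intermediate
10 | [(1Z)-3-(chloromagnesiooxy)-2-(2-Dec-ethyl)prop-1-en-1-yl]magnesium bromide | CC1=C(CC/C(=C/[Mg]Br)CO[Mg]Cl)[C@@]2(C)CCCC(C)(C)[C@@H]2CC1 | intermediate
11 | methyl 2-[(2Z)-4-hydroxy-3-(2-Dec-ethyl)but-2-en-1-yl]furan-3-carboxylate | CC1=C(CC/C(=C/Cc3occc3C(=O)OC)CO)[C@@]2(C)CCCC(C)(C)[C@@H]2CC1 | intermediate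
12 | (2Z)-4-[3-(hydroxymethyl)furan-2-yl]-2-(2-Dec-ethyl)but-2-en-1-ol | CC1=C(CC/C(=C/Cc3occc3CO)CO)[C@@]2(C)CCCC(C)(C)[C@@H]2CC1 | intermediate
13 | bis-TBS ether of 12 | CC1=C(CC/C(=C/Cc3occc3CO[Si](C)(C)C(C)(C)C)CO[Si](C)(C)C(C)(C)C)[C@@]2(C)CCCC(C)(C)[C@@H]2CC1 | intermediate
14 | 2-{4-(TBSO-methyl)-5-[(2Z)-4-(TBSO)-3-(2-Dec-ethyl)but-2-en-1-yl]furan-2-yl}-4,4,5,5-tetramethyl-1,3,2-dioxaborolane | CC1=C(CC/C(=C/Cc3oc(B4OC(C)(C)C(C)(C)O4)cc3CO[Si](C)(C)C(C)(C)C)CO[Si](C)(C)C(C)(C)C)[C@@]2(C)CCCC(C)(C)[C@@H]2CC1 | intermediate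
15 | 2-({4-(TBSO-methyl)-5-[(2Z)-4-(TBSO)-3-(2-Dec-ethyl)but-2-en-1-yl]furan-2-yl}oxy)-4,4,5,5-tetramethyl-1,3,2-dioxaborolane | CC1=C(CC/C(=C/Cc3oc(OB4OC(C)(C)C(C)(C)O4)cc3CO[Si](C)(C)C(C)(C)C)CO[Si](C)(C)C(C)(C)C)[C@@]2(C)CCCC(C)(C)[C@@H]2CC1 | intermediate
16 | 4-(TBSO-methyl)-5-[(2Z)-4-(TBSO)-3-(2-Dec-ethyl)but-2-en-1-yl]furan-2(3H)-one | CC1=C(CC/C(=C/CC3=C(CO[Si](C)(C)C(C)(C)C)CC(=O)O3)CO[Si](C)(C)C(C)(C)C)[C@@]2(C)CCCC(C)(C)[C@@H]2CC1 | intermediate
17 | (5R)-4-(TBSO-methyl)-5-[(2Z)-4-(TBSO)-3-(2-Dec-ethyl)but-2-en-1-yl]furan-2(5H)-one | CC1=C(CC/C(=C/C[C@H]3OC(=O)C=C3CO[Si](C)(C)C(C)(C)C)CO[Si](C)(C)C(C)(C)C)[C@@]2(C)CCCC(C)(C)[C@@H]2CC1 | intermediate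
18 | 16-epi-luffarin L, (5R)-4-(hydroxymethyl)-5-[(2Z)-4-hydroxy-3-{2-[(4aS,8aS)-2,5,5,8a-tetramethyl-3,4,4a,5,6,7,8,8a-octahydronaphthalen-1-yl]ethyl}but-2-en-1-yl]furan-2(5H)-one | CC1=C(CC/C(=C/C[C@H]2OC(=O)C=C2CO)CO)[C@@]2(C)CCCC(C)(C)[C@@H]2CC1 | target

## Step count and risk

Total steps: 10. Longest linear sequence: 9 (steps 1–3 and 5–10, from sclareolide); step 4 is the one-step side branch.

**Step 9 (most likely to fail).** The telescoped oxidation and proton transfer may give low enantioselectivity, or racemic butenolide from background ketonisation. The fallback sets out from 13 and sets C16 by reagent-controlled carbonyl reduction instead of proton transfer: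
- Dye-sensitised photooxygenation (O2, rose bengal, hν, i-Pr2NEt, CH2Cl2, −78 °C) adds singlet oxygen across the furan to the furan endoperoxide F1.
- Base-induced Kornblum–DeLaMare fragmentation in the same flask gives the 5-hydroxy-5-alkyl butenolide F2.
- K2CO3/MeI in DMF opens it to the Z-configured γ-keto enoate methyl ester F3.
- (S)-2-methyl-CBS-oxazaborolidine with catecholborane (toluene, −78 °C) reduces the enone carbonyl to the 16R hydroxy ester F4, which lactonises with loss of methanol and comes back to the route at 17.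

**Step 5.** The one-pot copper-mediated alkylation of the alkenylmagnesium may be outrun by attack on the ester or by base-induced isomerisation of the skipped diene. The fallback sets out from 10:
- Quench with I2 to isolate the (2Z)-vinyl iodide F5.
- Make the furfurylzinc bromide F6 from 6 (Zn dust, LiCl, THF).
- Join F5 and F6 by Negishi coupling (Pd(PPh3)4, THF, 25 °C), which comes back to the route at 11 under neutral conditions.

**Step 1.** The one-pot E1 opening may give too much of the trisubstituted and exocyclic alkene isomers or re-lactonise. The fallback sets out from 1 and separates ring opening, dehydration and alkene equilibration: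
- Saponify (KOH, aqueous MeOH) to the potassium hydroxy carboxylate F7.
- Alkylate with MeI in DMF to the 8-hydroxy methyl ester F8.
- Dehydrate with SOCl2/pyridine at −78 °C to the exocyclic alkene ester F9 (with some trisubstituted isomer).
- Isomerise with aqueous HI in benzene at 85 °C into the tetrasubstituted alkene, coming back to the route at 2.

## Further compounds

F1 | step 9 | furan endoperoxide, 1-[(2Z)-4-(TBSO)-3-(2-Dec-ethyl)but-2-en-1-yl]-6-(TBSO-methyl)-2,3,7-trioxabicyclo[2.2.1]hept-5-ene (mixture at the bridgeheads) | CC1=C(CC/C(=C/CC34OOC(O3)C=C4CO[Si](C)(C)C(C)(C)C)CO[Si](C)(C)C(C)(C)C)[C@@]2(C)CCCC(C)(C)[C@@H]2CC1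
F2 | step 9 | 5-hydroxy-4-(TBSO-methyl)-5-[(2Z)-4-(TBSO)-3-(2-Dec-ethyl)but-2-en-1-yl]furan-2(5H)-one (both C5 epimers) | CC1=C(CC/C(=C/CC3(O)OC(=O)C=C3CO[Si](C)(C)C(C)(C)C)CO[Si](C)(C)C(C)(C)C)[C@@]2(C)CCCC(C)(C)[C@@H]2CC1
F3 | step 9 | methyl (2Z,6Z)-3,7-bis(TBSO-methyl)-4-oxo-9-Dec-nona-2,6-dienoate | CC1=C(CC/C(=C/CC(=O)/C(CO[Si](C)(C)C(C)(C)C)=C\C(=O)OC)CO[Si](C)(C)C(C)(C)C)[C@@]2(C)CCCC(C)(C)[C@@H]2CC1
F4 | step 9 | methyl (2Z,4R,6Z)-4-hydroxy-3,7-bis(TBSO-methyl)-9-Dec-nona-2,6-dienoate | CC1=C(CC/C(=C/C[C@@H](O)/C(CO[Si](C)(C)C(C)(C)C)=C\C(=O)OC)CO[Si](C)(C)C(C)(C)C)[C@@]2(C)CCCC(C)(C)[C@@H]2CC1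
F5 | step 5 | (2Z)-3-iodo-2-(2-Dec-ethyl)prop-2-en-1-ol | CC1=C(CC/C(=C/I)CO)[C@@]2(C)CCCC(C)(C)[C@@H]2CC1
F6 | step 5 | [3-(methoxycarbonyl)furan-2-yl]methylzinc bromide | COC(=O)c1ccoc1C[Zn]Br
F7 | step 1 | potassium 2-[(1R,2R,4aS,8aS)-2-hydroxy-2,5,5,8a-tetramethyldecahydronaphthalen-1-yl]acetate | C[C@]12CCCC([C@@H]1CC[C@@](O)([C@@H]2CC(=O)[O-])C)(C)C.[K+]
F8 | step 1 | methyl 2-[(1R,2R,4aS,8aS)-2-hydroxy-2,5,5,8a-tetramethyldecahydronaphthalen-1-yl]acetate | C[C@]12CCCC([C@@H]1CC[C@@](O)([C@@H]2CC(=O)OC)C)(C)C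
F9 | step 1 | methyl 2-[(1S,4aS,8aS)-5,5,8a-trimethyl-2-methylidenedecahydronaphthalen-1-yl]acetate | C[C@]12CCCC([C@@H]1CCC(=C)[C@@H]2CC(=O)OC)(C)C
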